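## Structural features

Numbering used throughout: ring A (cyclopentane) C1–C2–C3–C4–C9, ring B (cyclohexane) C4–C5–C6–C7–C8–C9, ring C (cycloheptane) C5–C6–C14–C13–C12–C11–C10, C15 (methyl on C12), C16 (methyl on C6), C17 (CH2OAc on C9), lactone carbons C18 (on C3), C19 (=CH2) and C20 (C=O, bound through oxygen to C2); β is the face of C17, α the opposite face. The three carbocycles are fused angularly, A/B across C4–C9 and B/C across C5–C6, both trans, and the two quaternary carbons C9 (β-CH2OAc) and C6 (α-CH3) sit para on ring B and anti to each other. The stereocentres C2–C3–C4–C5–C6 are contiguous, with C9 attached to C4: H2, H3 and H4 are all α, so the α-methylene-γ-butyrolactone (ring D) is cis-fused to ring A on the β face, syn to the axial C17 group, and 5-H is β. Ring C carries a trisubstituted 12β,13β-epoxide, anti to the axial C16 methyl. Fragile groups are the exocyclic enoate (Michael acceptor, polymerises, adds bases), the acid-labile epoxide and the primary acetate (hydride- and base-labile). The real difficulty is the trans-fused A/B unit with its quaternary C9 and the all-cis C2/C3/C4 array that puts the lactone on the more hindered face, together with the anti relation of C9 to the C5/C6 pair. The key step exploits that, with C2 at the ketone level and C3=C4 unsaturated, the unit C1H2–C2(=O)–C3H=C4 on quaternary C9 is the retron of a Pauson–Khand reaction (C2 from carbon monoxide, C3≡C4 an alkyne, C9=C1 a 1,1-disubstituted alkene), and its first bond, C4–C9, is also the last bond of ring B.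

## Logic of the disconnections

23 to 22. The two C–O bonds of the epoxide (C12–O, C13–O) are cut. The epoxide is the most acid-labile group and C12=C13 is the only electron-rich alkene of 22, so it goes in last. This removes two stereocentres; the forward step must attack the β face and leave C18=C19 alone.

22 to 20 (through 21). The C3–C18 bond and the C4–H bond are cut, which opens the lactone to a propiolate ester on a 2β-oxygen next to a C3=C4 alkene. One ester tether then supplies the lactone ring, the exocyclic methylene and the centres C3 and C4; the trans A/B fusion becomes a question of which face of a C4 radical takes up hydrogen. The forward step needs 5-exo closure through the tether and hydrogen transfer to the α face.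

20 to 18 and 19, then 18 to 17. The ester C–O bond and the C2–H bond are cut. This leaves an enone with no stereocentre in ring A except C9. The forward reduction must give the 2β-alcohol, because the tether face decides C3.

17 to 16 (key). The bonds C4–C9, C2–C3 and C1–C2 are cut, with C2 returned as carbon monoxide. Rings A and B and the quaternary centre C9 vanish together, and the precursor is a monocyclic cycloheptene that carries an ethynyl group and a chain. In one sentence: an intramolecular Pauson–Khand reaction of the monocyclic 1,7-enyne 16 closes rings A and B at once. The forward step must insert a 1,1-disubstituted alkene and fix C9 relative to C5/C6.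

16 to 13 (through 15 and 14). The acetate C–O bond, the C3–C4 bond (one-carbon homologation of an aldehyde) and the aldehyde C–H bond are cut back to a Weinreb amide. The acetate is placed after all hydride and base steps and before the cycloaddition, so no protecting group is needed.

13 to 10 and 11. The sp3–sp2 bond C8–C9 is cut. Fragment 11 brings C9, C1 and C17 with the oxygen already in place. The forward step needs hydroboration of the one monosubstituted alkene only.

10 to 9 to 8. The C12=C13 double bond is cut (ring-closing metathesis), and the amide is traced to the acid. Ring C then comes from an open chain; the forward step must choose the seven-membered closure over other alkene pairings.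

8 to 6, then to 4 and 5, then to 1. The C5–C6 bond is cut as an Ireland–Claisen retron, which sets the vicinal quaternary/tertiary pair from alkene and enolate geometry. The ester is split into 4 and 5, and 4 is taken back to 1 by cutting the C6–CH3 and C7–C8 bonds. The forward rearrangement needs a chiral boron controller for the absolute configuration.

## Other disconnections considered

Alternative 1: The first plan that comes to mind is annulative. Ring B is cut by a Robinson retron, ring A by an alkylation/aldol retron, and the lactone is added last by enolate alkylation and methylenation. The forward key step is an asymmetric Robinson annulation to the bicyclic dienone A1, then Birch reductive alkylation to set C5 and C4. The chosen plan is preferred because here C9 must be made quaternary on a finished ring B by two separate enolate alkylations. C3 would be set on a preformed ring A, where a substituent is expected to prefer the α position, away from the axial C17 group. The annulation carbonyls must also be removed or moved, so the sequence should be clearly longer.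

Alternative 2: Cut C2–C3, C18–C20 and C20–O, so that ring A and the lactone close in one carbonylative [2+2+1] reaction (hetero-Pauson–Khand, Mo(CO)6 or Ru3(CO)12 under CO) of the allenyl aldehyde A2. This gives the α-methylene lactone directly. However, both new centres would have to form with the metallacycle on the β face, in a syn-pentane relation to the axial C17 group. The α face is open, so the 2,3-bis-epimer A3 is the expected main product. A2 also needs ring B with C4, C5, C6 and C9 already set, which brings back the stepwise chemistry of alternative 1.

Alternative 3: Make the skeleton without the C17 oxygen (C9 methyl, as in A4) by the same cycloaddition and add the oxygen late. The forward key step is a C–H functionalisation directed by the 2β-hydroxyl, which is 1,3-syn to that methyl: hydridosilyl ether formation, rhodium-catalysed δ-C–H silylation and Tamao–Fleming oxidation. The chosen plan is preferred because the directing oxygen is the one that must become the lactone oxygen, so the resulting 1,4-diol needs two extra differentiation steps. The allylic C–H bonds of ring C would compete, and fragment 11 delivers the same oxygen at no cost in step 6.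

Key step: step 10

Assumption: the (S,S)-configured bromoborane of step 3 is taken to give the (2S,3R)-acid 8; if the sense of induction is the opposite, the (R,R)-reagent is used and nothing else changes.

## Steps

Step 1
Reactants: 1 pent-1-en-4-yne
Product: 4 (2E)-3-methylhexa-2,5-dien-1-ol, via alkenylalane 2 (not isolated), via lithium alkenylaluminate 3 (not isolated)
Conditions: AlMe3, Cp2ZrCl2 (25 mol %), CH2Cl2, 0 °C to rt; n-BuLi, THF, −78 to 0 °C; (CH2O)n, rt; 1 M HCl
Reagents that add atoms: trimethylaluminium C[Al](C)C; formaldehyde (as paraformaldehyde) C=O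
Why: Zirconium-catalysed carboalumination (Negishi carboalumination) should add CH3 and Al syn across the terminal alkyne with Al on the terminal carbon, and the aluminate is then hydroxymethylated with retention, so CH3 ends cis to CH2OH (E); the isolated alkene is far less reactive.

Step 2
Reactants: 4 (2E)-3-methylhexa-2,5-dien-1-ol; 5 5-methylhex-5-enoic acid
Product: 6 (2E)-3-methylhexa-2,5-dien-1-yl 5-methylhex-5-enoate
Conditions: DCC, DMAP (cat.), CH2Cl2, 0 °C to rt
Reagents that add atoms: none
Why: Steglich esterification of a primary allylic alcohol; no stereocentre is formed and the alkene geometry is not touched.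

Step 3
Reactants: 6 (2E)-3-methylhexa-2,5-dien-1-yl 5-methylhex-5-enoate
Product: 8 (2S,3R)-3-ethenyl-3-methyl-2-(3-methylbut-3-en-1-yl)hex-5-enoic acid, via boron ketene acetal 7 (not isolated)
Conditions: (4S,5S)-2-bromo-1,3-bis{[3,5-bis(trifluoromethyl)phenyl]sulfonyl}-4,5-diphenyl-1,3,2-diazaborolidine (1.2 equiv), i-Pr2NEt, CH2Cl2, −78 °C, then −20 to 4 °C; aqueous work-up
Reagents that add atoms: none
Why: Enantioselective boron-mediated Ireland–Claisen rearrangement: the Z(O)-boron ketene acetal (alkyl chain cis to O–B) and the (E)-alkene should react through a chair in which the C10 chain on C5 and the allyl group on C6 are both equatorial, which gives the required relative configuration of the new C5–C6 bond. The C2-symmetric sulfonamide ligand on boron selects one of the two enantiomeric chairs and so fixes the absolute configuration of C5 and C6.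

Step 4
Reactants: 8 (2S,3R)-3-ethenyl-3-methyl-2-(3-methylbut-3-en-1-yl)hex-5-enoic acid
Product: 9 (2S,3R)-3-ethenyl-N-methoxy-N,3-dimethyl-2-(3-methylbut-3-en-1-yl)hex-5-enamide
Conditions: MeNHOMe·HCl, EDC·HCl, DMAP (cat.), i-Pr2NEt, CH2Cl2, 0 °C to rt
Reagents that add atoms: N,O-dimethylhydroxylamine hydrochloride CNOC.Cl
Why: Carbodiimide amide coupling to the Weinreb amide, chosen so that the later reduction stops cleanly at the aldehyde; the hindered α-centre C5 is not expected to epimerise under these mild conditions.

Step 5
Reactants: 9 (2S,3R)-3-ethenyl-N-methoxy-N,3-dimethyl-2-(3-methylbut-3-en-1-yl)hex-5-enamide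
Product: 10 (1S,2R)-2-ethenyl-N-methoxy-N,2,5-trimethylcyclohept-4-ene-1-carboxamide
Conditions: second-generation Grubbs catalyst RuCl2(=CHPh)(PCy3)(H2IMes) (5 mol %), CH2Cl2 (2 mM), 40 °C
Reagents that add atoms: none
Why: Ring-closing metathesis: the carbene should load on the unhindered allyl terminus, from which only closure onto the isopropenyl group (ring C, C12=C13) is possible, since closure onto the vinyl group on the same carbon would give a cyclobutene. The vinyl group on quaternary C6 is too hindered to initiate, and no stereocentre is affected.

Step 6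
Reactants: 10 (1S,2R)-2-ethenyl-N-methoxy-N,2,5-trimethylcyclohept-4-ene-1-carboxamide; 11 2-bromoprop-2-en-1-ol
Product: 13 (1S,2S)-2-[3-(hydroxymethyl)but-3-en-1-yl]-N-methoxy-N,2,5-trimethylcyclohept-4-ene-1-carboxamide, via B-alkyl-9-BBN borane 12 (not isolated)
Conditions: 9-BBN-H, THF, 0 °C to rt; then 11, Pd(dppf)Cl2 (5 mol %), AsPh3, aq. K3PO4, DMF, rt to 50 °C
Reagents that add atoms: none
Why: Anti-Markovnikov hydroboration of the only monosubstituted alkene, then B-alkyl Suzuki–Miyaura coupling with the vinyl bromide, should form C8–C9 and bring in C1 and C17 with its free hydroxyl; the change of the C6 descriptor from R to S is only a change of CIP priorities.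

Step 7
Reactants: 13 (1S,2S)-2-[3-(hydroxymethyl)but-3-en-1-yl]-N-methoxy-N,2,5-trimethylcyclohept-4-ene-1-carboxamide
Product: 14 (1S,2S)-2-[3-(hydroxymethyl)but-3-en-1-yl]-2,5-dimethylcyclohept-4-ene-1-carbaldehyde
Conditions: i-Bu2AlH (2.5 equiv), THF, −78 °C; Rochelle salt work-up
Reagents that add atoms: none
Why: Weinreb amide reduction stops at the aldehyde through the chelated tetrahedral intermediate; the first equivalent of hydride is used by the free hydroxyl, and the cold, buffered work-up should keep C5 from epimerising.

Step 8
Reactants: 14 (1S,2S)-2-[3-(hydroxymethyl)but-3-en-1-yl]-2,5-dimethylcyclohept-4-ene-1-carbaldehyde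
Product: 15 2-{2-[(1S,7S)-7-ethynyl-1,4-dimethylcyclohept-3-en-1-yl]ethyl}prop-2-en-1-ol
Conditions: dimethyl (1-diazo-2-oxopropyl)phosphonate, K2CO3, MeOH, 0 °C to rt
Reagents that add atoms: dimethyl (1-diazo-2-oxopropyl)phosphonate CC(=O)C(=[N+]=[N-])P(=O)(OC)OC
Why: Ohira–Bestmann (Seyferth–Gilbert) homologation turns the aldehyde C4 into the terminal alkyne C4≡C3; the free alcohol is tolerated and the hindered α-centre C5 should survive the mild carbonate conditions.

Step 9
Reactants: 15 2-{2-[(1S,7S)-7-ethynyl-1,4-dimethylcyclohept-3-en-1-yl]ethyl}prop-2-en-1-ol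
Product: 16 2-{2-[(1S,7S)-7-ethynyl-1,4-dimethylcyclohept-3-en-1-yl]ethyl}prop-2-en-1-yl acetate
Conditions: Ac2O, pyridine, DMAP (cat.), CH2Cl2, 0 °C
Reagents that add atoms: acetic anhydride CC(=O)OC(C)=O
Why: Standard acetylation of the primary alcohol installs the C17 acetate of the target after the last hydride and base steps; no later step attacks it.

Step 10
Reactants: 16 2-{2-[(1S,7S)-7-ethynyl-1,4-dimethylcyclohept-3-en-1-yl]ethyl}prop-2-en-1-yl acetate
Product: 17 tricyclic enone (rings A, B and C closed; C2 ketone, C3=C4 and C12=C13 double bonds, 5β-H, 6α-CH3, 9β-CH2OAc)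
Conditions: Co2(CO)8 (20 mol %), tetramethylthiourea (1.2 equiv), CO (1 atm), toluene, 70 °C
Reagents that add atoms: carbon monoxide [C-]#[O+]
Why: Intramolecular Pauson–Khand [2+2+1] cycloaddition: the terminal alkyne forms its Co2(CO)6 complex, loss of CO lets the C9=C1 alkene coordinate and insert into the Co–C4 bond, CO then inserts into the Co–C1 bond and reductive elimination joins C2 to C3. Ring B closes in the insertion step through C4–C9 (6-exo with respect to the C5–C6–C7–C8 tether) and ring A closes through C1–C2 and C2–C3 around the inserted CO; the tether fixes the regiochemistry. The closest known reaction type is the cobalt-mediated cyclocarbonylation of 1,7-enynes with 1,1-disubstituted alkenes to angularly substituted bicyclo[4.3.0]nonenones. The only new stereocentre is C9: ring B must form as a chair that is trans-fused to ring C (C10 and C14 equatorial, C16 axial), and the nearly planar cyclopentenone can span C9 and sp2 C4 only if C1 is equatorial on C9, which puts C17 axial on the β face, anti to the axial α-methyl on C6. The C9 epimer would need a boat ring B. The step needs chemoselectivity for the side-chain alkene over C12=C13, which is secured because using the ring alkene would build a bridged bicycle with a bridgehead quaternary carbon, and it needs the alkyne and the chain to be gauche, which their trans relation on C5/C6 from step 3 provides.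

Step 11
Reactants: 17 tricyclic enone
Product: 18 2β-allylic alcohol (2S; otherwise as 17)
Conditions: (R)-2-methyl-CBS-oxazaborolidine (20 mol %), catecholborane, toluene, −78 °C
Reagents that add atoms: none
Why: Corey–Bakshi–Shibata 1,2-reduction under reagent control: with the alkenyl carbon C3 as the large flank and C1H2 as the small one, the (R)-catalyst should deliver hydride to the α face of C2 and give the 2β-alcohol. Reagent control is chosen because C17 and C8 flank the planar ring A about equally, so the substrate bias is weak.

Step 12
Reactants: 18 2β-allylic alcohol; 19 propiolic acid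
Product: 20 2β-propiolate ester of 18
Conditions: DCC, DMAP (5 mol %), CH2Cl2, −20 to 0 °C
Reagents that add atoms: none
Why: Steglich esterification with retention at C2 attaches the three lactone carbons C18–C20 to the β-oxygen; low temperature limits conjugate addition to the ynoate.

Step 13
Reactants: 20 2β-propiolate ester
Product: 22 12,13-deoxy target (α-methylene-γ-butyrolactone; 2β-O, 3α-H, 4α-H, 5β-H, 6α-CH3, 9β-CH2OAc, C12=C13), via vinylstannane 21 (not isolated)
Conditions: Bu3SnH (1.3 equiv), AIBN (0.1 equiv), PhH (5 mM), 80 °C, syringe pump; then TsOH·H2O, CH2Cl2, 0 °C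
Reagents that add atoms: none
Why: Tin-mediated radical cyclisation of an allylic propiolate: the stannyl radical adds to C19, the vinyl radical at C18 closes 5-exo-trig onto C3 and, being tied to the 2β-oxygen, can only give the cis-fused lactone with C18 β. The C4 radical should take hydrogen from the stannane on the α face, because the β face is blocked by the adjacent axial C17 group, the axial 5-H and the new lactone, which gives the trans A/B fusion. Protodestannylation of the vinylstannane then frees the exocyclic methylene.

Step 14
Reactants: 22 12,13-deoxy target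
Product: 23 target CNP0149939.1 (12β,13β-epoxide of 22)
Conditions: mCPBA, NaHCO3, CH2Cl2, 0 °C
Reagents that add atoms: 3-chloroperoxybenzoic acid OOC(=O)c1cccc(Cl)c1
Why: Prilezhaev epoxidation: the peracid should attack the electron-rich trisubstituted C12=C13 alkene and leave the electron-poor enoate; attack is expected on the β face, away from the axial C16 methyl that covers the α face of ring C.

## Compound list

1 | pent-1-en-4-yne | C=CCC#C | starting material
2 | dimethyl[(1E)-2-methylpenta-1,4-dien-1-yl]alumane | C[Al](C)/C=C(\C)CC=C | intermediate (not isolated)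
3 | lithium butyl(dimethyl)[(1E)-2-methylpenta-1,4-dien-1-yl]aluminate | [Li+].CCCC[Al-](C)(C)/C=C(\C)CC=C | intermediate (not isolated)
4 | (2E)-3-methylhexa-2,5-dien-1-ol | OC/C=C(\C)CC=C | intermediate
5 | 5-methylhex-5-enoic acid | C=C(C)CCCC(=O)O | starting material
6 | (2E)-3-methylhexa-2,5-dien-1-yl 5-methylhex-5-enoate | C=C(C)CCCC(=O)OC/C=C(\C)CC=C | intermediate
7 | Z(O)-boron ketene acetal of 6 bearing the (4S,5S)-diazaborolidine | C=C(C)CC/C=C(\OB1N(S(=O)(=O)c2cc(cc(c2)C(F)(F)F)C(F)(F)F)[C@@H](c2ccccc2)[C@H](c2ccccc2)N1S(=O)(=O)c1cc(cc(c1)C(F)(F)F)C(F)(F)F)OC/C=C(\C)CC=C | intermediate (not isolated)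
8 | (2S,3R)-3-ethenyl-3-methyl-2-(3-methylbut-3-en-1-yl)hex-5-enoic acid | C=C[C@@](C)(CC=C)[C@H](CCC(C)=C)C(=O)O | intermediate
9 | (2S,3R)-3-ethenyl-N-methoxy-N,3-dimethyl-2-(3-methylbut-3-en-1-yl)hex-5-enamide | C=C[C@@](C)(CC=C)[C@H](CCC(C)=C)C(=O)N(C)OC | intermediate
10 | (1S,2R)-2-ethenyl-N-methoxy-N,2,5-trimethylcyclohept-4-ene-1-carboxamide | C=C[C@@]1(C)CC=C(C)CC[C@@H]1C(=O)N(C)OC | intermediate
11 | 2-bromoprop-2-en-1-ol | OCC(Br)=C | starting material
12 | (1S,2S)-2-[2-(9-borabicyclo[3.3.1]nonan-9-yl)ethyl]-N-methoxy-N,2,5-trimethylcyclohept-4-ene-1-carboxamide | C1CC2CCCC(C1)B2CC[C@@]1(C)CC=C(C)CC[C@@H]1C(=O)N(C)OC | intermediate (not isolated)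
13 | (1S,2S)-2-[3-(hydroxymethyl)but-3-en-1-yl]-N-methoxy-N,2,5-trimethylcyclohept-4-ene-1-carboxamide | C=C(CO)CC[C@@]1(C)CC=C(C)CC[C@@H]1C(=O)N(C)OC | intermediate
14 | (1S,2S)-2-[3-(hydroxymethyl)but-3-en-1-yl]-2,5-dimethylcyclohept-4-ene-1-carbaldehyde | C=C(CO)CC[C@@]1(C)CC=C(C)CC[C@@H]1C=O | intermediate
15 | 2-{2-[(1S,7S)-7-ethynyl-1,4-dimethylcyclohept-3-en-1-yl]ethyl}prop-2-en-1-ol | C=C(CO)CC[C@@]1(C)CC=C(C)CC[C@@H]1C#C | intermediate
16 | 2-{2-[(1S,7S)-7-ethynyl-1,4-dimethylcyclohept-3-en-1-yl]ethyl}prop-2-en-1-yl acetate | C=C(COC(C)=O)CC[C@@]1(C)CC=C(C)CC[C@@H]1C#C | intermediate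
17 | tricyclic enone (C2 ketone, C3=C4, C12=C13, 5β-H, 6α-CH3, 9β-CH2OAc) | O=C1C[C@]2(COC(C)=O)CC[C@@]3(C)CC=C(C)CC[C@@H]3C2=C1 | intermediate
18 | 2β-allylic alcohol (2S) derived from 17 | O[C@H]1C[C@]2(COC(C)=O)CC[C@@]3(C)CC=C(C)CC[C@@H]3C2=C1 | intermediate
19 | propiolic acid (prop-2-ynoic acid) | C#CC(=O)O | starting material
20 | 2β-propiolate ester of 18 | C#CC(=O)O[C@H]1C[C@]2(COC(C)=O)CC[C@@]3(C)CC=C(C)CC[C@@H]3C2=C1 | intermediate
21 | α-(tributylstannylmethylene) lactone (E/Z mixture at C18=C19) | CCCC[Sn](CCCC)(CCCC)C=C1C(=O)O[C@H]2C[C@]3(COC(C)=O)CC[C@@]4(C)CC=C(C)CC[C@@H]4[C@H]3[C@@H]12 | intermediate (not isolated)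
22 | 12,13-deoxy target (α-methylene lactone with C12=C13) | C=C1C(=O)O[C@H]2C[C@]3(COC(C)=O)CC[C@@]4(C)CC=C(C)CC[C@@H]4[C@H]3[C@@H]12 | intermediate
23 | CNP0149939.1 | C=C1C(=O)O[C@H]2C[C@]3(COC(C)=O)CC[C@@]4(C)C[C@H]5O[C@@]5(C)CC[C@@H]4[C@H]3[C@@H]12 | target

## Step count and least certain steps

Total step count: 14. Longest linear sequence: 14 steps (1 to 23; 5, 11 and 19 enter as purchased materials).

Step 10 (key step). The most likely failure is slow insertion of the 1,1-disubstituted alkene in the six-ring-forming mode, so that alkyne oligomerisation or loss of the cobalt complex wins. The cause is that a quaternary centre is formed in the C–C bond-forming step. Fallback, from 16 back to 17: Markovnikov hydrobromination of the alkyne (B-bromo-9-BBN, then AcOH) should give the 2-bromoalkene F1. A 6-exo Heck carbopalladation onto C9 with carbonylative termination (Pd(OAc)2, PPh3, CO, Et3N, 2-(trimethylsilyl)ethanol) should give the 2-(trimethylsilyl)ethyl ester F2; the alkylpalladium at C1 has no β-hydrogen and is trapped by CO. Buffered fluoride would free the carboxylic acid F3. Its acid chloride, treated with SnCl4 at −78 °C, should acylate the exocyclic C4=C3 alkene at C3 and lose a proton to give 17. In this sequence the C9 configuration rests on the chair-like Heck insertion, and any C9 epimer would have to be removed at the stage of F2.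

Step 13. Two things may go wrong. The vinyl radical may take hydrogen before the ester reaches the s-cis rotamer needed for closure, because esters prefer the s-trans form; and hydrogen may be delivered to the β face of the C4 radical (cis A/B fusion) if the axial C16 methyl hinders the α face more than estimated. Acid-induced migration of the C12=C13 alkene during destannylation is a lesser risk. Fallback, from 18 back to 22: ethoxyallene and NBS should convert 18 into the mixed 2-bromoallyl ethyl acetal F4. Ueno–Stork cyclisation (Bu3SnH, AIBN) through the flexible acetal tether should give the cyclic ethyl acetal F5, and Jones oxidation (CrO3, H2SO4, acetone) would give 22 without a tin-bearing product.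

Step 3. Enolisation and rearrangement of the hindered, 3,3-disubstituted allyl ester may be slow, the enolate geometry may erode (C5 epimer), and the enantioselection may be incomplete. Fallback, from 6 back to 8: LDA in THF/DMPU with Me3SiCl should give the (Z)-silyl ketene acetal F6, which rearranges on warming to the racemic acid, that is 8 together with its (2R,3S)-enantiomer F7. Crystallisation with the enantiomer of 1-phenylethylamine that precipitates the (2S,3R)-acid as the ammonium salt F8, then acidification, returns 8.

Step 11. Facial selectivity may be poor if the catalyst's preference is mismatched with a substrate bias; a 2α-alcohol would carry the lactone to the wrong face. Fallback, from 17 back to 20: the (S)-catalyst, which is then the matched one, is used to make the 2α-alcohol F9 on purpose, and Mitsunobu esterification with 19 (PPh3, DIAD) inverts C2 and gives 20 directly.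

Step 14. The flexible seven-membered ring may give poor facial selectivity or attack on the α face. Fallback, from 22 back to 23: NBS in aqueous acetone should form the bromonium ion on the face the peracid prefers and water opens it at tertiary C12 from the other face, which gives the bromohydrin F10. K2CO3 in acetone then closes the epoxide on the face opposite to the one attacked first.

## Further compounds

F1 | step 10 | 2-{2-[(1S,7S)-7-(1-bromoethenyl)-1,4-dimethylcyclohept-3-en-1-yl]ethyl}prop-2-en-1-yl acetate | C=C(COC(C)=O)CC[C@@]1(C)CC=C(C)CC[C@@H]1C(Br)=C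
F2 | step 10 | 2-(trimethylsilyl)ethyl ester of the B/C-bicyclic acid (4-methylidene, 9β-CH2OAc, 9α-CH2CO2R) | C[Si](C)(C)CCOC(=O)C[C@]1(COC(C)=O)CC[C@@]2(C)CC=C(C)CC[C@@H]2C1=C
F3 | step 10 | B/C-bicyclic carboxylic acid (4-methylidene, 9β-CH2OAc, 9α-CH2CO2H) | OC(=O)C[C@]1(COC(C)=O)CC[C@@]2(C)CC=C(C)CC[C@@H]2C1=C
F4 | step 13 | mixed 2-bromoallyl ethyl acetal of 18 (acetal carbon as a mixture) | C=C(Br)C(OCC)O[C@H]1C[C@]2(COC(C)=O)CC[C@@]3(C)CC=C(C)CC[C@@H]3C2=C1
F5 | step 13 | cyclic ethyl acetal corresponding to 22 (C20 as OEt acetal, mixture at C20) | C=C1C(OCC)O[C@H]2C[C@]3(COC(C)=O)CC[C@@]4(C)CC=C(C)CC[C@@H]4[C@H]3[C@@H]12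
F6 | step 3 | (Z)-trimethylsilyl ketene acetal of 6 | C=C(C)CC/C=C(\O[Si](C)(C)C)OC/C=C(\C)CC=C
F7 | step 3 | (2R,3S)-3-ethenyl-3-methyl-2-(3-methylbut-3-en-1-yl)hex-5-enoic acid | C=C[C@](C)(CC=C)[C@@H](CCC(C)=C)C(=O)O
F8 | step 3 | 1-phenylethan-1-aminium salt of 8 (the SMILES omits the configuration of the enantiopure amine) | C=C[C@@](C)(CC=C)[C@H](CCC(C)=C)C(=O)[O-].CC([NH3+])c1ccccc1
F9 | step 11 | 2α-allylic alcohol (C2 epimer of 18) | O[C@@H]1C[C@]2(COC(C)=O)CC[C@@]3(C)CC=C(C)CC[C@@H]3C2=C1
F10 | step 14 | bromohydrin of 22 (13α-Br, 12β-OH) | C=C1C(=O)O[C@H]2C[C@]3(COC(C)=O)CC[C@@]4(C)C[C@H](Br)[C@](O)(C)CC[C@@H]4[C@H]3[C@@H]12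
A1 | alternative 1 | (4aS)-4a,7-dimethyl-3,4,4a,5,8,9-hexahydro-2H-benzo[7]annulen-2-one | O=C1C=C2CCC(C)=CC[C@]2(C)CC1
A2 | alternative 2 | allenyl aldehyde (rings B and C; 9β-CH2OAc, 9α-CH2CHO, 4β-propa-1,2-dienyl) | O=CC[C@]1(COC(C)=O)CC[C@@]2(C)CC=C(C)CC[C@@H]2[C@H]1C=C=C
A3 | alternative 2 | 2,3-bis-epimer of 22 (lactone on the α face) | C=C1C(=O)O[C@@H]2C[C@]3(COC(C)=O)CC[C@@]4(C)CC=C(C)CC[C@@H]4[C@H]3[C@H]12
A4 | alternative 3 | C9-methyl analogue of 18 (no oxygen on C17) | O[C@H]1C[C@]2(C)CC[C@@]3(C)CC=C(C)CC[C@@H]3C2=C1
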